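**Retrosynthetic overview**
1. C19–C20 is the central σ-bond of the terminal 1,5-diene C17=C18–C19–C20–C21=C22. Both atoms are allylic CH2 groups, and C20–C21=C22(CH3)–C30–O maps atom for atom onto 2-methyl-2-vinyloxirane. The bond is cut to a C25 allyl pinacolboronate (boron on C19) and isoprene monoxide, joined by a Pd-catalysed ring-opening allyl–allyl coupling that also sets the 21E alkene and delivers the C30 oxygen.
2. C12–C13 is cut by a B-alkyl Suzuki–Miyaura coupling of a 9β-vinyl cis-decalin diol with (2E,6E)-7-iodo-2,6-dimethylhepta-2,6-dien-1-ol (carboalumination/iodination, then SeO2 oxidation).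
3. C9–C11 and the C8 carbinol come from anti opening of an 8α,9α-epoxide by vinylcopper. The epoxide is reached through the bromohydrin formed on the convex β face of a cis-octalin.
4. Rings: ring B is bought as (S)-carvone (C5 stereocentre). Allylation and then methylation anti to the isopropenyl group set C10. Ring A is closed afterwards by an Fe–H HAT radical alkene–aldehyde cyclisation (C3–C4 bond), which creates the gem-dimethyl C4 and locks the cis fusion.
5. After the coupling only acetylation of the primary allylic C30–OH and oxidation of C3–OH remain.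

Key step: step 14

Remark: the SMILES is read literally, so H-5 lies on the same face as the C-10 methyl (cis-fused decalin), H-9 on the opposite face, the C-8 methyl syn and the C-8 hydroxyl anti to the C-10 methyl (5S,8R,9R,10S); the terpenoid numbering of the target (decalin C1–C10, chain C11–C22 outward from C9, acetoxymethyl carbon C30) is used for all intermediates (carvone C=O = C9, its methyl-bearing carbon = C8, its CH2 next to C=O = C10, the isopropenyl carbon = C4), and β means the face of the C-10 methyl.

Step 1
Reactants: 1 (S)-(+)-carvone; 2 allyl bromide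
Product: 3 (5S,6R)-6-allylcarvone
Conditions: LDA, THF, −78 °C; then 2, −78 to 0 °C
Reagents that add atoms: none
Why: Kinetic α′-enolate alkylation of a cross-conjugated enone brings in C1–C3; the allyl group should enter anti to the isopropenyl group, but this centre (C10) is planarised again in step 2, so its configuration here does not matter.

Step 2
Reactants: 3 (5S,6R)-6-allylcarvone
Product: 4 (5R,6S)-6-allyl-6-methylcarvone
Conditions: LDA, THF, −78 °C; then MeI, DMPU, −78 to 0 °C
Reagents that add atoms: methyl iodide, CI
Why: In this second kinetic enolate alkylation MeI should attack the C10 enolate carbon anti to the neighbouring C5 isopropenyl group (1,2-induction), which sets the quaternary centre C10 with the methyl trans and the three-carbon arm cis to the isopropenyl unit, that is, the later cis ring fusion.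

Step 3
Reactants: 4 (5R,6S)-6-allyl-6-methylcarvone
Product: 6 (5R,6S)-6-allyl-2,6-dimethyl-5-(prop-1-en-2-yl)cyclohex-1-en-1-yl triflate, via lithium enolate 5 (not isolated)
Conditions: L-Selectride, THF, −78 °C; then N-(5-chloro-2-pyridyl)bis(trifluoromethanesulfonimide), −78 to 0 °C
Reagents that add atoms: N-(5-chloro-2-pyridyl)bis(trifluoromethanesulfonimide), O=S(=O)(N(c1ccc(Cl)cn1)S(=O)(=O)C(F)(F)F)C(F)(F)F
Why: Conjugate hydride reduction of the β-unsubstituted enone (1,2-attack is blocked by quaternary C10) gives enolate 5 regiospecifically, and O-triflation fixes the double bond at C8=C9; no stereocentre is made.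

Step 4
Reactants: 6 (5R,6S)-6-allyl-2,6-dimethyl-5-(prop-1-en-2-yl)cyclohex-1-en-1-yl triflate
Product: 7 (3R,4R)-3-allyl-1,3-dimethyl-4-(prop-1-en-2-yl)cyclohex-1-ene
Conditions: Pd(OAc)2 (cat.), PPh3 (cat.), HCO2H, n-Bu3N, DMF, 60 °C
Reagents that add atoms: none
Why: Pd-catalysed formate hydrogenolysis of an alkenyl triflate replaces OTf by H, so that steps 3 and 4 together move the ring alkene from C7=C8 to C8=C9 and delete the C9 oxygen; excess formate should outrun the strained 4-exo/5-endo Heck closures onto the pendant alkenes.

Step 5
Reactants: 7 (3R,4R)-3-allyl-1,3-dimethyl-4-(prop-1-en-2-yl)cyclohex-1-ene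
Product: 8 3-[1,3-dimethyl-6-(prop-1-en-2-yl)cyclohex-2-en-1-yl]propanal (configuration as in 7)
Conditions: PdCl2(PhCN)2, CuCl2·2H2O, AgNO2 (all cat.), t-BuOH/MeNO2, O2 (1 atm), rt
Reagents that add atoms: dioxygen, O=O (oxygen relayed through nitrite)
Why: The nitrite-modified, aldehyde-selective (anti-Markovnikov) Wacker oxidation is established for terminal alkenes whose homoallylic carbon is quaternary; only the monosubstituted alkene should bind Pd(II), while the 1,1-di- and trisubstituted alkenes stay untouched.

Step 6
Reactants: 8 3-[1,3-dimethyl-6-(prop-1-en-2-yl)cyclohex-2-en-1-yl]propanal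
Product: 9 cis-fused 4,4,8,10-tetramethyl-Δ8(9)-octalin-3β-ol (H-5 and 10-CH3 both β)
Conditions: Fe(acac)3 (cat.), PhSiH3, EtOH, 60 °C
Reagents that add atoms: none
Why: Fe–H hydrogen-atom transfer to the less hindered 1,1-disubstituted alkene gives the tertiary C4 radical, which adds 6-exo to the tethered aldehyde (MHAT radical alkene–carbonyl cyclisation), closing ring A and creating the gem-dimethyl C4; the fusion is cis because both arms already sit on the α face of ring B, and the C3 carbinol should form equatorial (3β) through a chair transition state and is erased in step 16.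

Step 7
Reactants: 9 cis-fused 4,4,8,10-tetramethyl-Δ8(9)-octalin-3β-ol
Product: 11 8α,9α-epoxy-cis-decalin-3β-ol, via bromohydrin 10 (not isolated)
Conditions: NBS, acetone/H2O, 0 °C; then K2CO3, MeOH, rt
Reagents that add atoms: water, O; N-bromosuccinimide, O=C1CCC(=O)N1Br (bromine stays only in 10)
Why: In this halohydrin route to the epoxide the bromonium ion should form on the convex β face (ring A is folded under the α face) and water opens it anti at the tertiary carbon C8 (Markovnikov, trans-diaxial), which sets C8 as 8α-OH/8β-CH3; base then closes the ring with inversion at C9 to the α-epoxide that direct peracid attack on the β face would not give.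

Step 8
Reactants: 11 8α,9α-epoxy-cis-decalin-3β-ol
Product: 12 9β-vinyl-4,4,8β,10β-tetramethyl-cis-decalin-3β,8α-diol
Conditions: CH2=CHMgBr (excess), CuI (cat.), THF, −20 °C to rt; aq. NH4Cl
Reagents that add atoms: vinylmagnesium bromide, C=C[Mg]Br
Why: Copper-catalysed Grignard opening of a trisubstituted epoxide should proceed by SN2 attack at the secondary carbon C9 from the open β face, anti to the C–O bond (trans-diaxial, Fürst–Plattner rule), which sets C9 with the vinyl group β and leaves the tertiary 8α-alkoxide; the first equivalent of Grignard reagent only deprotonates the C3 hydroxyl.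

Step 9
Reactants: 13 5-bromo-2-methylpent-2-ene
Product: 14 6-methylhept-5-en-1-yne
Conditions: lithium acetylide–ethylenediamine complex, DMSO, 10 °C to rt
Reagents that add atoms: lithium acetylide–ethylenediamine complex, [Li]C#C.NCCN
Why: This is a plain SN2 alkylation of lithium acetylide by a primary homoallylic bromide.

Step 10
Reactants: 14 6-methylhept-5-en-1-yne
Product: 16 (E)-1-iodo-2,6-dimethylhepta-1,5-diene, via alkenylalane 15 (not isolated)
Conditions: Me3Al, Cp2ZrCl2 (cat.), CH2Cl2, 0 °C to rt; then I2, THF, −30 °C
Reagents that add atoms: trimethylaluminium, C[Al](C)C; iodine, II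
Why: Negishi zirconium-catalysed syn-carboalumination of the terminal alkyne followed by iodinolysis with retention gives the E-iodoalkene (the later 13E alkene); the trisubstituted alkene does not carbometalate.

Step 11
Reactants: 16 (E)-1-iodo-2,6-dimethylhepta-1,5-diene
Product: 17 (2E,6E)-7-iodo-2,6-dimethylhepta-2,6-dien-1-ol
Conditions: SeO2 (cat.), t-BuOOH, salicylic acid (cat.), CH2Cl2, 0 °C to rt
Reagents that add atoms: tert-butyl hydroperoxide, CC(C)(C)OO (oxygen relayed through selenium dioxide, O=[Se]=O)
Why: In this Riley-type catalytic allylic oxidation the ene/[2,3]-sigmatropic sequence oxidises the E-methyl group of the electron-rich isopropylidene unit (17E geometry), while the iodoalkene is deactivated.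

Step 12
Reactants: 12 9β-vinyl-4,4,8β,10β-tetramethyl-cis-decalin-3β,8α-diol; 17 (2E,6E)-7-iodo-2,6-dimethylhepta-2,6-dien-1-ol
Product: 19 C25 triol (3β,8α,19-triol with 13E,17E-diene chain), via B-alkyl-9-BBN adduct 18 (not isolated)
Conditions: 9-BBN-H (excess), THF, rt to 50 °C; then 17, PdCl2(dppf) (cat.), AsPh3 (cat.), Cs2CO3, DMF/H2O, rt
Reagents that add atoms: 9-borabicyclo[3.3.1]nonane, [H]B1C2CCCC1CCC2 (boron stays only in 18)
Why: In the B-alkyl Suzuki–Miyaura coupling 9-BBN adds to the terminal carbon C12 of the vinyl group (the hydroxyls are only transiently borylated) and the sp3–sp2 coupling keeps the E-iodoalkene geometry, giving the 13E alkene without touching a stereocentre.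

Step 13
Reactants: 19 C25 triol
Product: 20 C25 allyl pinacolboronate (Bpin on C19; 3β,8α-diol)
Conditions: [Pd(MeCN)4](BF4)2 (cat.), B2pin2, DMSO/MeOH, rt
Reagents that add atoms: bis(pinacolato)diboron, CC1(C)OB(OC1(C)C)B1OC(C)(C)C(C)(C)O1
Why: Pd-catalysed direct borylation of an allylic alcohol runs through a π-allylpalladium intermediate, so boron should end on the unsubstituted terminus C19 with the E-alkene kept, and only the allylic C–O bond can ionise, so the C3 and C8 hydroxyls stay.

Step 14
Reactants: 20 C25 allyl pinacolboronate; 21 2-methyl-2-vinyloxirane (isoprene monoxide, racemic)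
Product: 23 (3S,5S,8R,9R,10S)-polypoda-13E,17E,21E-triene-3,8,30-triol, via pinacol borate ester 22 (not isolated)
Conditions: Pd2(dba)3 (cat.), DPEphos (cat.), THF, 25–40 °C, slow addition of 21 (excess); then aq. NH4Cl
Reagents that add atoms: none
Why: Proposed new method: Pd(0) ionises the allylic C–O bond of 21 to a zwitterionic (η3-allyl)palladium alkoxide whose own alkoxide binds the Bpin group of 20, so the resulting borate hands the C25 allyl group to palladium without external base, and C–C reductive elimination from the bis(allyl)palladium joins the two unsubstituted CH2 termini C19 and C20 to leave borate ester 22, which aqueous work-up hydrolyses to 23. The closest known reaction types are the Pd-catalysed allyl–allyl cross-coupling of allyl pinacolboronates with allylic carbonates or chlorides, which becomes linear-selective with monodentate or wide-bite-angle phosphines, and the base-free Pd-catalysed 1,4-opening of vinyl epoxides by alkenyl- and arylboron or -tin reagents; their combination on a β-methyl-γ-alkyl allylboronate has not been shown. No ring is closed and no stereocentre is made (the stereocentre of racemic 21 is erased on ionisation); the new stereo-element is the C21=C22 geometry, controlled by the preference of the π-allyl complex to hold the larger boron-bound oxidomethyl group syn and the methyl anti, which maps onto the E-alkene, while the 17E geometry of 20 should persist because its alkyl chain stays syn in every η3 form. The step needs head-to-head regioselectivity, and the substrate secures it, because every alternative would bond at C22 (a quaternary carbon) or at the branched C17 flanked by the C18 methyl, and the wide-bite-angle ligand disfavours the 3,3′-elimination that leads to branched dienes. Chemoselectivity rests on the neutral conditions: the secondary C3 and tertiary C8 hydroxyls and the other trisubstituted alkenes offer no allylic leaving group, and the allylic alkoxide of the product is too poor a leaving group to re-ionise. In one operation the step adds the last C5 unit, forms the C19–C20 bond, sets the third E-alkene and delivers the C30 oxygen at the right oxidation level.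

Step 15
Reactants: 23 (3S,5S,8R,9R,10S)-polypoda-13E,17E,21E-triene-3,8,30-triol
Product: 24 30-O-acetyl derivative of 23 (3β,8α-diol)
Conditions: Ac2O (1.1 equiv), pyridine, CH2Cl2, 0 °C
Reagents that add atoms: acetic anhydride, CC(=O)OC(C)=O
Why: Chemoselective acylation should take the unhindered primary allylic alcohol far faster than the secondary C3 hydroxyl next to the gem-dimethyl carbon or the tertiary C8 hydroxyl.

Step 16
Reactants: 24 30-O-acetyl derivative of 23
Product: 25 (5S,8R,9R,10S)-30-acetoxy-8-hydroxypolypoda-13E,17E,21E-trien-3-one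
Conditions: Dess–Martin periodinane, pyridine, CH2Cl2, 0 °C to rt
Reagents that add atoms: none
Why: Dess–Martin oxidation converts the only oxidisable (secondary) alcohol; the tertiary alcohol, the allylic acetate and the alkenes are inert, and C5 cannot epimerise because the quaternary C4 separates it from the new ketone.

**Compound list**
1 | (S)-(+)-carvone | CC1=CC[C@@H](CC1=O)C(C)=C | starting material
2 | allyl bromide | C=CCBr | starting material
3 | (5S,6R)-6-allylcarvone (allyl trans to isopropenyl) | CC1=CC[C@H](C(C)=C)[C@@H](CC=C)C1=O | intermediate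
4 | (5R,6S)-6-allyl-6-methylcarvone (methyl trans, allyl cis to isopropenyl) | CC1=CC[C@H](C(C)=C)[C@](C)(CC=C)C1=O | intermediate
5 | lithium enolate from conjugate reduction of 4 (not isolated) | [Li]OC1=C(C)CC[C@H](C(C)=C)[C@]1(C)CC=C | intermediate
6 | (5R,6S)-6-allyl-2,6-dimethyl-5-(prop-1-en-2-yl)cyclohex-1-en-1-yl triflate | O=S(=O)(OC1=C(C)CC[C@H](C(C)=C)[C@]1(C)CC=C)C(F)(F)F | intermediate
7 | (3R,4R)-3-allyl-1,3-dimethyl-4-(prop-1-en-2-yl)cyclohex-1-ene | CC1=C[C@@](C)(CC=C)[C@@H](C(C)=C)CC1 | intermediate
8 | 3-[1,3-dimethyl-6-(prop-1-en-2-yl)cyclohex-2-en-1-yl]propanal (configuration as in 7) | CC1=C[C@@](C)(CCC=O)[C@@H](C(C)=C)CC1 | intermediate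
9 | cis-fused 4,4,8,10-tetramethyl-Δ8(9)-octalin-3β-ol | CC1=C[C@@]2(C)CC[C@H](O)C(C)(C)[C@H]2CC1 | intermediate
10 | 9β-bromo-cis-decalin-3β,8α-diol, bromohydrin (not isolated) | Br[C@@H]1[C@@]2(C)CC[C@H](O)C(C)(C)[C@H]2CC[C@@]1(C)O | intermediate
11 | 8α,9α-epoxy-4,4,8,10-tetramethyl-cis-decalin-3β-ol | O1[C@H]2[C@@]3(C)CC[C@H](O)C(C)(C)[C@H]3CC[C@@]12C | intermediate
12 | 9β-vinyl-4,4,8β,10β-tetramethyl-cis-decalin-3β,8α-diol | C=C[C@@H]1[C@@]2(C)CC[C@H](O)C(C)(C)[C@H]2CC[C@@]1(C)O | intermediate
13 | 5-bromo-2-methylpent-2-ene | CC(C)=CCCBr | starting material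
14 | 6-methylhept-5-en-1-yne | C#CCCC=C(C)C | intermediate
15 | (E)-(2,6-dimethylhepta-1,5-dienyl)dimethylalane (not isolated) | C[Al](C)/C=C(\C)CCC=C(C)C | intermediate
16 | (E)-1-iodo-2,6-dimethylhepta-1,5-diene | I/C=C(\C)CCC=C(C)C | intermediate
17 | (2E,6E)-7-iodo-2,6-dimethylhepta-2,6-dien-1-ol | I/C=C(\C)CC/C=C(\C)CO | intermediate
18 | B-alkyl-9-BBN adduct of 12, boron on C12, hydroxyls drawn free (not isolated) | B1(CC[C@@H]2[C@@]3(C)CC[C@H](O)C(C)(C)[C@H]3CC[C@@]2(C)O)C2CCCC1CCC2 | intermediate
19 | C25 triol (3β,8α,19-triol, 13E,17E) | OC/C(C)=C/CC/C(C)=C/CC[C@@H]1[C@@]2(C)CC[C@H](O)C(C)(C)[C@H]2CC[C@@]1(C)O | intermediate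
20 | C25 allyl pinacolboronate (Bpin on C19) | CC1(C)OB(C/C(C)=C/CC/C(C)=C/CC[C@@H]2[C@@]3(C)CC[C@H](O)C(C)(C)[C@H]3CC[C@@]2(C)O)OC1(C)C | intermediate
21 | 2-methyl-2-vinyloxirane (isoprene monoxide, racemic) | CC1(C=C)CO1 | starting material
22 | C30 pinacol borate ester, O30–Bpin (not isolated) | CC1(C)OB(OC/C(C)=C/CC/C(C)=C/CC/C(C)=C/CC[C@@H]2[C@@]3(C)CC[C@H](O)C(C)(C)[C@H]3CC[C@@]2(C)O)OC1(C)C | intermediate
23 | (3S,5S,8R,9R,10S)-polypoda-13E,17E,21E-triene-3,8,30-triol | OC/C(C)=C/CC/C(C)=C/CC/C(C)=C/CC[C@@H]1[C@@]2(C)CC[C@H](O)C(C)(C)[C@H]2CC[C@@]1(C)O | intermediate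
24 | 30-O-acetate of 23 | CC(=O)OC/C(C)=C/CC/C(C)=C/CC/C(C)=C/CC[C@@H]1[C@@]2(C)CC[C@H](O)C(C)(C)[C@H]2CC[C@@]1(C)O | intermediate
25 | (5S,8R,9R,10S)-30-acetoxy-8-hydroxypolypoda-13E,17E,21E-trien-3-one | CC(=O)OC/C(C)=C/CC/C(C)=C/CC/C(C)=C/CC[C@@H]1[C@@]2(C)CCC(=O)C(C)(C)[C@H]2CC[C@@]1(C)O | target

**Step count**
Total steps: 16. Longest linear sequence: 13 (steps 1–8 and 12–16).

**Steps most likely to fail**

1. Step 14 (Proposed new method). Several processes could go wrong:
   - head-to-head regiocontrol may be lost in the reductive elimination (bonding through C17 or C22);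
   - the 21E geometry may erode through syn/anti equilibration of the π-allyl complex;
   - palladium may isomerise the vinyl epoxide before transmetalation;
   - the allylboronate may be protonated.

   The fallback sets out from 19 and returns at 23. The primary allylic hydroxyl of 19 is exchanged for chloride (MsCl, LiCl, 2,4,6-collidine, DMF, 0 °C) to give the C25 allylic chloride F1. Commercial 3-methylbut-2-enyl phenyl sulfone is oxidised at its E-methyl group (cat. SeO2, t-BuOOH) to (E)-2-methyl-4-(phenylsulfonyl)but-2-en-1-ol F2. The O,C-dilithio derivative of F2 (n-BuLi, THF/DMPU, −78 °C, used in excess) is alkylated by F1 at the sulfonyl-bearing carbon. This Biellmann-type sulfone coupling forms the same C19–C20 bond with fixed regiochemistry and preformed E-alkenes, and gives the C30 hydroxy sulfone F3. Pd-catalysed hydride hydrogenolysis (PdCl2(dppp), LiHBEt3, THF, 0 °C) then removes the sulfonyl group without moving the C21=C22 double bond and gives 23.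

2. Step 8. Attack at C9, a secondary carbon next to quaternary C10, may be too slow, so that magnesium-induced rearrangement or halide opening of the epoxide, or base-induced elimination to an allylic alcohol, takes over. The fallback sets out from 11 and returns at 12. The slimmest carbon nucleophile is used under Lewis-acid-free SN2 conditions (lithium acetylide–ethylenediamine, DMSO, 50–60 °C), which should open the epoxide anti at C9 to the 9β-ethynyl-3β,8α-diol F4. Semihydrogenation over Lindlar catalyst (H2, quinoline, EtOAc) then gives 12.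

3. Step 6. Addition of the tertiary radical to the C=O group is reversible, so premature hydrogen capture by the radical (plain hydrogenation of the isopropenyl group) or hydrosilylation of the aldehyde may win.

**Further compounds**
F1 | step 14 | C25 allylic chloride (Cl on C19; 3β,8α-diol) | ClC/C(C)=C/CC/C(C)=C/CC[C@@H]1[C@@]2(C)CC[C@H](O)C(C)(C)[C@H]2CC[C@@]1(C)O
F2 | step 14 | (E)-2-methyl-4-(phenylsulfonyl)but-2-en-1-ol | OC/C(C)=C/CS(=O)(=O)c1ccccc1
F3 | step 14 | C30 hydroxy sulfone (PhSO2 on C20, both epimers at C20) | OC/C(C)=C/C(C/C(C)=C/CC/C(C)=C/CC[C@@H]1[C@@]2(C)CC[C@H](O)C(C)(C)[C@H]2CC[C@@]1(C)O)S(=O)(=O)c1ccccc1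
F4 | step 8 | 9β-ethynyl-4,4,8β,10β-tetramethyl-cis-decalin-3β,8α-diol | C#C[C@@H]1[C@@]2(C)CC[C@H](O)C(C)(C)[C@H]2CC[C@@]1(C)O
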